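**Retrosynthetic overview**

1. Macrolide numbering: C1 lactone carbonyl, C3 (O‑bearing) and C4 the lactone‑carrying pair, C6 ketone, C9 the CH(CH3) carbon on O10. C1 and C6 are linked twice, by C2–C5 and by O10–C9–C8–C7, so the ten‑membered ring is the perimeter of a 2‑oxabicyclo[4.4.0]decene that lacks only the ring‑fusion bond C1–C6: target 24 ⇒ tricyclic enol ether 23 by peracid scission of a temporary C1=C6 bond (last step).
2. 23 ⇒ cis‑fused γ‑lactone 12 + bicyclic lactone 21: Claisen‑type union at the lactone α‑carbon, then cyclodehydration to the E‑alkylidene tetrahydrofuran.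
3. 12 ⇒ dienyl ester 7 (reagent‑controlled hydroboration of C3=C4, lactonisation with inversion at C3) ⇒ chroman acid 5 by Birch reduction: carbocycle C1–C6 is carried as a benzene ring.
4. Chroman ⇒ aryl propargyl ether 3: with C1–C6 aromatic, C6 is the arene carbon ortho to the ether oxygen O10 and C7–C8–C9 is its three‑carbon tether, so C6–C7 closes the pyran by a 6‑endo hydroarylation instead of a medium‑ring closure.
5. Ring order: pyran (step 2) → γ‑lactone on the carbocycle (step 7) → tetrahydropyran and its γ‑lactone in the side branch (steps 10–13) → alkylidene tetrahydrofuran (step 15) → ten‑membered ring by cleaving C1=C6 (step 16).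

Key step: step 2

Remark: (+)-IpcBH2 denotes the monoisopinocampheylborane derived from (−)-α-pinene, liberated beforehand from its commercial TMEDA adduct; the acid‑labile enol ethers 7–12, 22 and 23 are handled on base‑washed silica.

**Route**

Step 1
Reactants: 1 benzyl (4-hydroxyphenyl)acetate; 2 (S)-but-3-yn-2-ol
Product: 3 benzyl {4-[(2R)-but-3-yn-2-yloxy]phenyl}acetate
Conditions: PPh3, DIAD, THF, 0 °C → rt
Reagents that add atoms: none
Why: Mitsunobu etherification of the phenol proceeds by SN2 displacement of the alkoxyphosphonium ion, so the (S)-carbinol is inverted to the (R)-aryl ether that becomes C9 of the target.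

Step 2
Reactants: 3 benzyl {4-[(2R)-but-3-yn-2-yloxy]phenyl}acetate
Product: 4 benzyl [(2R)-2-methyl-2H-chromen-6-yl]acetate
Conditions: [Au(NCMe){P(t-Bu)2(2-biphenylyl)}]SbF6 (2 mol%), CH2Cl2, rt
Reagents that add atoms: none
Why: The cationic monovalent gold complex binds the terminal alkyne, the arene carbon ortho to the ether oxygen (chromene C4a, the future ketone carbon C6) attacks the terminal alkyne carbon (chromene C4, the future C7) in Friedel–Crafts fashion, and rearomatisation followed by protodeauration should release the 2H-chromene. The closest known reaction type is the gold- or platinum-catalysed intramolecular hydroarylation of aryl propargyl ethers to 2H-chromenes. The pyran ring closes in the 6-endo-dig mode. No stereocentre is created and no bond to C2 (the future C9) is made or broken, so the configuration fixed in step 1 should be carried through. The step needs 6-endo over 5-exo closure and a single arene position: the terminal alkyne on a three-atom O–C–C tether disfavours attack at the internal carbon (which would give a methylene-dihydrobenzofuran), and the para substituent leaves two equivalent ortho sites. After this one isomerisation all of C1–C9 and O10 of the ten-membered ring sit in a bicycle in which C1=C6 is an arene bond to be cut later.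

Step 3
Reactants: 4 benzyl [(2R)-2-methyl-2H-chromen-6-yl]acetate
Product: 5 [(2R)-2-methyl-3,4-dihydro-2H-chromen-6-yl]acetic acid
Conditions: H2 (1 atm), Pd/C (10%), EtOAc, rt
Reagents that add atoms: none
Why: Heterogeneous hydrogenation should saturate the styrenic C3=C4 bond and hydrogenolyse the benzyl ester in one operation, leaving the arene and the C2 stereocentre untouched.

Step 4
Reactants: 5 [(2R)-2-methyl-3,4-dihydro-2H-chromen-6-yl]acetic acid
Product: 7 methyl [(2R)-2-methyl-3,4,5,8-tetrahydro-2H-chromen-6-yl]acetate, via lithium carboxylate 6 (not isolated)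
Conditions: Li, NH3(l), THF, t-BuOH, −78 °C; NH3 evaporated; then MeI, DMF, 0 °C → rt
Reagents that add atoms: iodomethane, CI
Why: In the Birch reduction the three donor-substituted carbons (C8a, C4a, C6) stay sp2, so only the para-related unsubstituted pair C5/C8 is protonated, giving the tetrasubstituted enol ether C4a=C8a and the trisubstituted alkene C6=C7; the inert carboxylate is then O-methylated in the same flask.

Step 5
Reactants: 7 methyl [(2R)-2-methyl-3,4,5,8-tetrahydro-2H-chromen-6-yl]acetate
Product: 9 methyl [(2R,6S,7R)-7-hydroxy-2-methyl-3,4,5,6,7,8-hexahydro-2H-chromen-6-yl]acetate, via alkyl(isopinocampheyl)borane 8 (not isolated)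
Conditions: (+)-IpcBH2 (1.2 equiv), Et2O, −25 °C; then NaBO3·4H2O, THF/H2O, rt
Reagents that add atoms: sodium perborate, [Na+].[Na+].O[B-]1(O)OO[B-](O)(O)OO1
Why: Syn, anti-Markovnikov asymmetric hydroboration places boron on C7 of the trisubstituted alkene (the tetrasubstituted enol ether should be too hindered), the chiral borane selects the face (sense assigned by analogy with 1-methylcyclohexene), and oxidation with retention should give the trans alcohol with C6 (future C4) in its final configuration.

Step 6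
Reactants: 9 methyl [(2R,6S,7R)-7-hydroxy-2-methyl-3,4,5,6,7,8-hexahydro-2H-chromen-6-yl]acetate
Product: 10 methyl [(2R,6S,7R)-7-(methanesulfonyloxy)-2-methyl-3,4,5,6,7,8-hexahydro-2H-chromen-6-yl]acetate
Conditions: MsCl, Et3N, CH2Cl2, 0 °C
Reagents that add atoms: methanesulfonyl chloride, CS(=O)(=O)Cl
Why: Sulfonylation of the secondary alcohol (retention at C7) installs a leaving group trans to the acetate arm under basic conditions that the enol ether tolerates.

Step 7
Reactants: 10 methyl [(2R,6S,7R)-7-(methanesulfonyloxy)-2-methyl-3,4,5,6,7,8-hexahydro-2H-chromen-6-yl]acetate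
Product: 12 (3aS,7R,9aS)-7-methyl-3,3a,4,5,6,7,9,9a-octahydro-2H-furo[3,2-g]chromen-2-one, via lithium carboxylate 11 (not isolated)
Conditions: LiOH (1.2 equiv), THF/H2O, 0 °C → 40 °C
Reagents that add atoms: lithium hydroxide, [Li+].[OH-]
Why: Saponification followed by intramolecular SN2 displacement of the mesylate by the carboxylate (5-exo-tet, inversion at C7) should give the cis-fused γ-lactone with both ring-fusion centres (future C3 and C4) in the target configuration.

Step 8
Reactants: 13 1-(5-methylfuran-2-yl)ethan-1-one; 14 diethyl carbonate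
Product: 15 ethyl 3-(5-methylfuran-2-yl)-3-oxopropanoate
Conditions: NaH (2.2 equiv), THF, 65 °C; AcOH work-up
Reagents that add atoms: none
Why: Crossed Claisen condensation of the methyl ketone enolate with the non-enolisable carbonate is driven by deprotonation of the β-keto ester formed.

Step 9
Reactants: 15 ethyl 3-(5-methylfuran-2-yl)-3-oxopropanoate
Product: 16 ethyl (3S)-3-hydroxy-3-(5-methylfuran-2-yl)propanoate
Conditions: RuCl[(S,S)-TsDPEN](p-cymene) (1 mol%), HCO2H/Et3N (5:2), 30 °C
Reagents that add atoms: none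
Why: Noyori asymmetric transfer hydrogenation delivers hydride to the ketone face fixed by the heteroaryl–arene contact in the catalyst, which for aryl ketones with the (S,S)-ligand should give the (S)-carbinol.

Step 10
Reactants: 16 ethyl (3S)-3-hydroxy-3-(5-methylfuran-2-yl)propanoate
Product: 17 ethyl [(2S)-6-hydroxy-6-methyl-3-oxo-3,6-dihydro-2H-pyran-2-yl]acetate (both C6 anomers)
Conditions: NBS, NaHCO3, NaOAc, THF/H2O (4:1), 0 °C
Reagents that add atoms: water, O
Why: Achmatowicz rearrangement: oxidative opening of the furan to the cis-enedione and hemiketalisation by the carbinol oxygen give the pyranone without touching the carbinol stereocentre.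

Step 11
Reactants: 17 ethyl [(2S)-6-hydroxy-6-methyl-3-oxo-3,6-dihydro-2H-pyran-2-yl]acetate
Product: 18 ethyl [(2S,6R)-6-methyl-3-oxo-3,6-dihydro-2H-pyran-2-yl]acetate
Conditions: Et3SiH, CF3CO2H, CH2Cl2, −40 → 0 °C
Reagents that add atoms: none
Why: Ionic hydrogenation: the tertiary hemiketal ionises to the cyclic oxocarbenium ion and axial hydride delivery should give the 2,6-cis-dihydropyranone, the C2 substituent controlling C6.

Step 12
Reactants: 18 ethyl [(2S,6R)-6-methyl-3-oxo-3,6-dihydro-2H-pyran-2-yl]acetate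
Product: 19 ethyl [(2S,6R)-6-methyl-3-oxooxan-2-yl]acetate
Conditions: H2 (1 atm), Pd/C (10%), EtOAc, rt
Reagents that add atoms: none
Why: Catalytic hydrogenation of the enone C=C leaves ketone, ester and both stereocentres in place.

Step 13
Reactants: 19 ethyl [(2S,6R)-6-methyl-3-oxooxan-2-yl]acetate
Product: 21 (3aS,5R,7aS)-5-methylhexahydro-2H-furo[3,2-b]pyran-2-one, via hydroxy ester 20 (not isolated)
Conditions: LiBH(s-Bu)3, THF, −78 °C; AcOH; then TsOH·H2O (cat.), CH2Cl2, rt
Reagents that add atoms: none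
Why: The bulky hydride attacks the pyranone from the equatorial side to give the axial alcohol cis to the C2 acetate arm, which lactonises to the cis-fused bicyclic lactone.

Step 14
Reactants: 12 (3aS,7R,9aS)-7-methyl-3,3a,4,5,6,7,9,9a-octahydro-2H-furo[3,2-g]chromen-2-one; 21 (3aS,5R,7aS)-5-methylhexahydro-2H-furo[3,2-b]pyran-2-one
Product: 22 (3aS,7R,9aS)-3-{[(2S,3S,6R)-3-hydroxy-6-methyloxan-2-yl]acetyl}-7-methyl-3,3a,4,5,6,7,9,9a-octahydro-2H-furo[3,2-g]chromen-2-one (C3 epimers, in equilibrium with the cyclic hemiketal)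
Conditions: LiN(i-Pr)2 (1.1 equiv), THF, −78 °C; then 21 (1.3 equiv), −78 → −40 °C; AcOH
Reagents that add atoms: none
Why: Claisen-type addition of the lactone enolate of 12 to the lactone carbonyl of 21 stops at the lithium hemiketalate, which on work-up gives the hydroxy β-keto lactone; the new C3 centre is erased in the next step.

Step 15
Reactants: 22 hydroxy β-keto lactone
Product: 23 (3E,3aS,7R,9aS)-7-methyl-3-[(3aS,5R,7aS)-5-methylhexahydro-2H-furo[3,2-b]pyran-2-ylidene]-3,3a,4,5,6,7,9,9a-octahydro-2H-furo[3,2-g]chromen-2-one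
Conditions: PPTS (0.2 equiv), benzene, 4 Å molecular sieves, 40 °C
Reagents that add atoms: none
Why: Acid-catalysed cyclodehydration (hemiketal, oxocarbenium ion, loss of the lactone α-proton) gives the conjugated alkylidene tetrahydrofuran, and reversible protonation should settle on the E isomer, in which the ring oxygen is anti to the lactone carbonyl and the ring CH2 avoids allylic strain with C3a.

Step 16
Reactants: 23 tricyclic enol ether
Product: 24 Cordycicadin C
Conditions: mCPBA (2.2 equiv), NaHCO3, CH2Cl2, 0 °C → rt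
Reagents that add atoms: 3-chloroperbenzoic acid, O=C(OO)c1cccc(Cl)c1
Why: Epoxidation of the electron-rich tetrasubstituted ring-fusion enol ether, opening to the α-oxygenated oxocarbenium ion, addition of a second peracid and Criegee-type fragmentation cleave C4a–C8a into the C6 ketone and the C1 lactone carbonyl, unveiling the ten-membered ring while the electron-poor conjugated alkylidene and all stereocentres stay untouched.

**Compound list**

1 | benzyl (4-hydroxyphenyl)acetate | O=C(Cc1ccc(O)cc1)OCc1ccccc1 | starting material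
2 | (S)-but-3-yn-2-ol | C[C@H](O)C#C | starting material
3 | benzyl {4-[(2R)-but-3-yn-2-yloxy]phenyl}acetate | C[C@@H](Oc1ccc(CC(=O)OCc2ccccc2)cc1)C#C | intermediate
4 | benzyl [(2R)-2-methyl-2H-chromen-6-yl]acetate | C[C@@H]1C=Cc2cc(CC(=O)OCc3ccccc3)ccc2O1 | intermediate
5 | [(2R)-2-methyl-3,4-dihydro-2H-chromen-6-yl]acetic acid | C[C@@H]1CCc2cc(CC(=O)O)ccc2O1 | intermediate
6 | lithium [(2R)-2-methyl-3,4,5,8-tetrahydro-2H-chromen-6-yl]acetate | [Li+].C[C@@H]1CCC=5CC(CC(=O)[O-])=CCC=5O1 | intermediate (not isolated)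
7 | methyl [(2R)-2-methyl-3,4,5,8-tetrahydro-2H-chromen-6-yl]acetate | C[C@@H]1CCC=5CC(CC(=O)OC)=CCC=5O1 | intermediate
8 | (isopinocampheyl)[(2R,6S,7R)-6-(2-methoxy-2-oxoethyl)-2-methyl-3,4,5,6,7,8-hexahydro-2H-chromen-7-yl]borane | C[C@@H]1[C@@H](B[C@@H]2CC=3O[C@H](C)CCC=3C[C@H]2CC(=O)OC)C[C@H]4C[C@@H]1C4(C)C | intermediate (not isolated)
9 | methyl [(2R,6S,7R)-7-hydroxy-2-methyl-3,4,5,6,7,8-hexahydro-2H-chromen-6-yl]acetate | C[C@@H]1CCC=5C[C@@H](CC(=O)OC)[C@H](O)CC=5O1 | intermediate
10 | methyl [(2R,6S,7R)-7-(methanesulfonyloxy)-2-methyl-3,4,5,6,7,8-hexahydro-2H-chromen-6-yl]acetate | C[C@@H]1CCC=5C[C@@H](CC(=O)OC)[C@H](OS(C)(=O)=O)CC=5O1 | intermediate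
11 | lithium [(2R,6S,7R)-7-(methanesulfonyloxy)-2-methyl-3,4,5,6,7,8-hexahydro-2H-chromen-6-yl]acetate | [Li+].C[C@@H]1CCC=5C[C@@H](CC(=O)[O-])[C@H](OS(C)(=O)=O)CC=5O1 | intermediate (not isolated)
12 | (3aS,7R,9aS)-7-methyl-3,3a,4,5,6,7,9,9a-octahydro-2H-furo[3,2-g]chromen-2-one | C[C@@H]1CCC=5C[C@H]2CC(=O)O[C@H]2CC=5O1 | intermediate
13 | 1-(5-methylfuran-2-yl)ethan-1-one | CC(=O)c1ccc(C)o1 | starting material
14 | diethyl carbonate | CCOC(=O)OCC | starting material
15 | ethyl 3-(5-methylfuran-2-yl)-3-oxopropanoate | CCOC(=O)CC(=O)c1ccc(C)o1 | intermediate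
16 | ethyl (3S)-3-hydroxy-3-(5-methylfuran-2-yl)propanoate | CCOC(=O)C[C@H](O)c1ccc(C)o1 | intermediate
17 | ethyl [(2S)-6-hydroxy-6-methyl-3-oxo-3,6-dihydro-2H-pyran-2-yl]acetate | CCOC(=O)C[C@@H]1OC(C)(O)C=CC1=O | intermediate
18 | ethyl [(2S,6R)-6-methyl-3-oxo-3,6-dihydro-2H-pyran-2-yl]acetate | CCOC(=O)C[C@@H]1O[C@H](C)C=CC1=O | intermediate
19 | ethyl [(2S,6R)-6-methyl-3-oxooxan-2-yl]acetate | CCOC(=O)C[C@@H]1O[C@H](C)CCC1=O | intermediate
20 | ethyl [(2S,3S,6R)-3-hydroxy-6-methyloxan-2-yl]acetate | CCOC(=O)C[C@@H]1O[C@H](C)CC[C@@H]1O | intermediate (not isolated)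
21 | (3aS,5R,7aS)-5-methylhexahydro-2H-furo[3,2-b]pyran-2-one | O=C1C[C@@H]2O[C@H](C)CC[C@@H]2O1 | intermediate
22 | (3aS,7R,9aS)-3-{[(2S,3S,6R)-3-hydroxy-6-methyloxan-2-yl]acetyl}-7-methyl-3,3a,4,5,6,7,9,9a-octahydro-2H-furo[3,2-g]chromen-2-one | C[C@@H]1CCC=5C[C@H]2C(C(=O)C[C@@H]3O[C@H](C)CC[C@@H]3O)C(=O)O[C@H]2CC=5O1 | intermediate
23 | (3E,3aS,7R,9aS)-7-methyl-3-[(3aS,5R,7aS)-5-methylhexahydro-2H-furo[3,2-b]pyran-2-ylidene]-3,3a,4,5,6,7,9,9a-octahydro-2H-furo[3,2-g]chromen-2-one | C[C@@H]1CCC=5C[C@H]2/C(=C3/C[C@@H]4O[C@H](C)CC[C@@H]4O3)C(=O)O[C@H]2CC=5O1 | intermediate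
24 | Cordycicadin C | C[C@@H]1CCC(=O)C[C@H]2/C(=C3/C[C@@H]4O[C@H](C)CC[C@@H]4O3)C(=O)O[C@H]2CC(=O)O1 | target

**Step count and risks**

Total step count: 16. Longest linear sequence: 10 steps (steps 1–7 and 14–16).

Steps most likely to fail:

1. Step 5. The chiral borane may discriminate poorly between the two faces of a 1-alkylcyclohexene-type alkene, and slow hydroboration of the enol ether may compete. The fallback sets out from 7 and replaces reagent control by enzymatic control. Hydroboration with 9-BBN (one B–H, no chiral information) should give the B-alkyl-9-borabicyclo[3.3.1]nonane adducts F1, and perborate oxidation then gives 9 together with its ring diastereomer methyl [(2R,6R,7S)-7-hydroxy-2-methyl-3,4,5,6,7,8-hexahydro-2H-chromen-6-yl]acetate F2. Acylation with vinyl acetate and Burkholderia cepacia lipase should convert only the (7R)-alcohol into methyl [(2R,6S,7R)-7-acetoxy-2-methyl-3,4,5,6,7,8-hexahydro-2H-chromen-6-yl]acetate F3, which is separated from unreacted F2. Methanolysis (K2CO3, MeOH) of F3 returns to the route at compound 9.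

2. Step 14. Proton exchange between the lactone enolate and the enolisable lactone 21 may outrun addition, leading to self-condensation and stalled conversion. The fallback sets out from 21 and uses an acyl donor that does not enolise under the conditions. Aminolysis with MeNH(OMe)·HCl and i-PrMgCl gives 2-[(2S,3S,6R)-3-hydroxy-6-methyloxan-2-yl]-N-methoxy-N-methylacetamide F4, which is silylated (TBSOTf, 2,6-lutidine) to 2-[(2S,3S,6R)-3-(tert-butyldimethylsilyloxy)-6-methyloxan-2-yl]-N-methoxy-N-methylacetamide F5. Acylation of the lithium enolate of 12 with F5 should give the silylated β-keto lactone (3aS,7R,9aS)-3-{[(2S,3S,6R)-3-(tert-butyldimethylsilyloxy)-6-methyloxan-2-yl]acetyl}-7-methyl-3,3a,4,5,6,7,9,9a-octahydro-2H-furo[3,2-g]chromen-2-one F6. Desilylation (Bu4NF buffered with AcOH) returns to the route at compound 22.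

3. Step 16. The peracid may over-oxidise (Baeyer–Villiger attack on the new ketone, epoxidation of the alkylidene), or the first epoxide may be trapped without fragmenting. The fallback sets out from 23 and separates oxidation from cleavage. Dihydroxylation of the electron-rich enol ether (OsO4 cat., N-methylmorpholine N-oxide) should give the α-hydroxy hemiketal (3E,3aS,7R,9aS)-4a,8a-dihydroxy-7-methyl-3-[(3aS,5R,7aS)-5-methylhexahydro-2H-furo[3,2-b]pyran-2-ylidene]decahydro-2H-furo[3,2-g]chromen-2-one F7. Glycol cleavage of F7 with Pb(OAc)4 (CH2Cl2, K2CO3, 0 °C) returns to the route at compound 24.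

**Further compounds**

F1 | step 5 | 9-[(2R)-6-(2-methoxy-2-oxoethyl)-2-methyl-3,4,5,6,7,8-hexahydro-2H-chromen-7-yl]-9-borabicyclo[3.3.1]nonane (both 6,7-trans diastereomers) | C[C@@H]1CCC=5CC(CC(=O)OC)C(B2C3CCCC2CCC3)CC=5O1
F2 | step 5 | methyl [(2R,6R,7S)-7-hydroxy-2-methyl-3,4,5,6,7,8-hexahydro-2H-chromen-6-yl]acetate | C[C@@H]1CCC=5C[C@H](CC(=O)OC)[C@@H](O)CC=5O1
F3 | step 5 | methyl [(2R,6S,7R)-7-acetoxy-2-methyl-3,4,5,6,7,8-hexahydro-2H-chromen-6-yl]acetate | C[C@@H]1CCC=5C[C@@H](CC(=O)OC)[C@H](OC(C)=O)CC=5O1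
F4 | step 14 | 2-[(2S,3S,6R)-3-hydroxy-6-methyloxan-2-yl]-N-methoxy-N-methylacetamide | CON(C)C(=O)C[C@@H]1O[C@H](C)CC[C@@H]1O
F5 | step 14 | 2-[(2S,3S,6R)-3-(tert-butyldimethylsilyloxy)-6-methyloxan-2-yl]-N-methoxy-N-methylacetamide | CON(C)C(=O)C[C@@H]1O[C@H](C)CC[C@@H]1O[Si](C)(C)C(C)(C)C
F6 | step 14 | (3aS,7R,9aS)-3-{[(2S,3S,6R)-3-(tert-butyldimethylsilyloxy)-6-methyloxan-2-yl]acetyl}-7-methyl-3,3a,4,5,6,7,9,9a-octahydro-2H-furo[3,2-g]chromen-2-one | C[C@@H]1CCC=5C[C@H]2C(C(=O)C[C@@H]3O[C@H](C)CC[C@@H]3O[Si](C)(C)C(C)(C)C)C(=O)O[C@H]2CC=5O1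
F7 | step 16 | (3E,3aS,7R,9aS)-4a,8a-dihydroxy-7-methyl-3-[(3aS,5R,7aS)-5-methylhexahydro-2H-furo[3,2-b]pyran-2-ylidene]decahydro-2H-furo[3,2-g]chromen-2-one (cis-diol, both faces) | C[C@@H]1CCC5(O)C[C@H]2/C(=C3/C[C@@H]4O[C@H](C)CC[C@@H]4O3)C(=O)O[C@H]2CC5(O)O1
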